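**Plan**
- Retrosynthesis: the O–Si bond of a phenol silyl ether is cut first, then the C4'–C5' bond of the side chain (C1' to C13' counted outward from chroman C2). The chroman half is then cut at C2'–C3' and C1'–C2', the chain half at C9'–C10'.
- Enabling feature: C4' is a methine that carries a methyl group between two plain methylene chains. This is what a vinyl group C4'=CH2 becomes after taking up an alkyl group at its inner carbon and a metal (later hydrogen) at its outer carbon. The target's own alkene C12'=C13' is 1,1-disubstituted and does not take part.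
- Chroman half: the chroman ring and C2 come intact from (S)-Trolox. Ester, silyl ether, aldehyde, vinyl, hydroxyethyl, tosylate and allyl coupling give the 2-(pent-4-enyl)chroman 9.
- Chain half: an Evans allylation sets C8'. Reduction, tosylation and a copper-catalysed Grignard coupling add the isopropenyl end to give diene 17.
- Union: hydroalumination of the monosubstituted alkene of 17, zirconium-catalysed asymmetric alkylalumination of 9 (C4' set by the chiral zirconocene) and protonolysis. Desilylation ends the route.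

Key step: step 12

Assumption: the (−)-antipode of (NMI)2ZrCl2 (NMI = 1-neomenthylindenyl), which turns 1-alkenes and Me3Al into (R)-2-methylalkan-1-ols after oxidation, is taken to deliver higher n-alkyl groups to the same alkene face; if the sense were opposite, the (+)-antipode would be used.

**Step 1**
Reactants: 1 (S)-Trolox
Product: 2 methyl (2S)-6-hydroxy-2,5,7,8-tetramethylchromane-2-carboxylate
Conditions: MeOH, H2SO4 (cat.), reflux
Reagents that add atoms: methanol, CO
Why: Fischer esterification; C2 is quaternary and cannot epimerise.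

**Step 2**
Reactants: 2 methyl (2S)-6-hydroxy-2,5,7,8-tetramethylchromane-2-carboxylate
Product: 3 methyl (2S)-6-(tert-butyldimethylsilyloxy)-2,5,7,8-tetramethylchromane-2-carboxylate
Conditions: TBSCl, imidazole, DMF, 60 °C
Reagents that add atoms: tert-butyldimethylsilyl chloride, CC(C)(C)[Si](C)(C)Cl
Why: Imidazole-promoted silylation of the hindered phenol masks the oxidation-prone and acidic OH for the organometallic steps that follow.

**Step 3**
Reactants: 3 methyl (2S)-6-(tert-butyldimethylsilyloxy)-2,5,7,8-tetramethylchromane-2-carboxylate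
Product: 4 (2S)-6-(tert-butyldimethylsilyloxy)-2,5,7,8-tetramethylchromane-2-carbaldehyde
Conditions: iBu2AlH (1.1 equiv), toluene, −78 °C; then MeOH, aq. KNaC4H4O6
Reagents that add atoms: none
Why: Partial reduction of an ester by iBu2AlH; the tetrahedral aluminium hemiacetal, held by the neighbouring ring oxygen, should persist at −78 °C and release the aldehyde only on work-up.

**Step 4**
Reactants: 4 (2S)-6-(tert-butyldimethylsilyloxy)-2,5,7,8-tetramethylchromane-2-carbaldehyde
Product: 5 tert-butyldimethyl{[(2S)-2,5,7,8-tetramethyl-2-vinylchroman-6-yl]oxy}silane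
Conditions: Ph3PCH3Br, KOtBu, THF, 0 to 23 °C
Reagents that add atoms: methylenetriphenylphosphorane, made in the flask from methyltriphenylphosphonium bromide (C[P+](c1ccccc1)(c1ccccc1)c1ccccc1.[Br-]) and KOtBu, C=P(c1ccccc1)(c1ccccc1)c1ccccc1
Why: Wittig methylenation of a non-enolisable aldehyde, so the adjacent quaternary stereocentre is safe.

**Step 5**
Reactants: 5 tert-butyldimethyl{[(2S)-2,5,7,8-tetramethyl-2-vinylchroman-6-yl]oxy}silane
Product: 7 2-[(2S)-6-(tert-butyldimethylsilyloxy)-2,5,7,8-tetramethylchroman-2-yl]ethanol, via B-alkyl-9-BBN adduct 6 (not isolated)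
Conditions: 9-BBN, THF, 0 to 23 °C; then NaBO3·4H2O, H2O, 23 °C
Reagents that add atoms: sodium perborate, [Na+].[O-]OB=O
Why: Hydroboration–oxidation; the bulky borane should place boron on the terminal carbon of the vinyl group next to the quaternary centre, and perborate oxidises the C–B bond without strong base that could cleave the aryl silyl ether.

**Step 6**
Reactants: 7 2-[(2S)-6-(tert-butyldimethylsilyloxy)-2,5,7,8-tetramethylchroman-2-yl]ethanol
Product: 8 2-[(2S)-6-(tert-butyldimethylsilyloxy)-2,5,7,8-tetramethylchroman-2-yl]ethyl 4-methylbenzenesulfonate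
Conditions: TsCl, Et3N, DMAP (cat.), CH2Cl2, 0 to 23 °C
Reagents that add atoms: p-toluenesulfonyl chloride, Cc1ccc(cc1)S(=O)(=O)Cl
Why: Sulfonylation of an unhindered primary alcohol.

**Step 7**
Reactants: 8 2-[(2S)-6-(tert-butyldimethylsilyloxy)-2,5,7,8-tetramethylchroman-2-yl]ethyl 4-methylbenzenesulfonate
Product: 9 tert-butyldimethyl{[(2R)-2,5,7,8-tetramethyl-2-(pent-4-en-1-yl)chroman-6-yl]oxy}silane
Conditions: allylMgBr (3 equiv), Li2CuCl4 (5 mol %), THF, −78 to 0 °C
Reagents that add atoms: allylmagnesium bromide, C=CC[Mg]Br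
Why: Copper-catalysed Grignard–tosylate coupling (Kochi–Schlosser type) at an unbranched primary carbon, which the aryl silyl ether should tolerate at or below 0 °C.

**Step 8**
Reactants: 10 (4R)-4-benzyl-3-propanoyl-1,3-oxazolidin-2-one
Product: 12 (4R)-4-benzyl-3-[(2S)-2-methylpent-4-enoyl]-1,3-oxazolidin-2-one, via sodium Z-enolate 11 (not isolated)
Conditions: NaN(SiMe3)2, THF, −78 °C; then allyl iodide, −78 to −45 °C
Reagents that add atoms: allyl iodide, C=CCI
Why: Evans asymmetric alkylation; the chelated Z-enolate is attacked on the face away from the benzyl group, which should set the (S) centre that becomes C8'.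

**Step 9**
Reactants: 12 (4R)-4-benzyl-3-[(2S)-2-methylpent-4-enoyl]-1,3-oxazolidin-2-one
Product: 13 (2S)-2-methylpent-4-en-1-ol
Conditions: LiBH4, H2O (1 equiv), Et2O, 0 °C; aq. NaOH
Reagents that add atoms: none
Why: Reductive removal of the oxazolidinone auxiliary by borohydride at the exocyclic carbonyl, which does not touch the α-stereocentre.

**Step 10**
Reactants: 13 (2S)-2-methylpent-4-en-1-ol
Product: 14 (2S)-2-methylpent-4-en-1-yl 4-methylbenzenesulfonate
Conditions: TsCl, Et3N, DMAP (cat.), CH2Cl2, 0 to 23 °C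
Reagents that add atoms: p-toluenesulfonyl chloride, Cc1ccc(cc1)S(=O)(=O)Cl
Why: Sulfonylation of the primary alcohol, which also makes the volatile C6 unit easier to handle.

**Step 11**
Reactants: 14 (2S)-2-methylpent-4-en-1-yl 4-methylbenzenesulfonate; 15 4-bromo-2-methylbut-1-ene
Product: 17 (4R)-4,8-dimethylnona-1,8-diene, via homoallyl Grignard reagent 16 (not isolated)
Conditions: 15, Mg, THF, 40 °C; then 14, Li2CuCl4 (5 mol %), THF, −78 to 23 °C
Reagents that add atoms: none
Why: Copper-catalysed Grignard–tosylate coupling (Kochi–Schlosser type), well known for β-methyl-branched primary tosylates; the stereocentre is not involved and only its descriptor changes.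

**Step 12**
Reactants: 17 (4R)-4,8-dimethylnona-1,8-diene; 9 tert-butyldimethyl{[(2R)-2,5,7,8-tetramethyl-2-(pent-4-en-1-yl)chroman-6-yl]oxy}silane
Product: 20 tert-butyldimethyl{[(2R)-2,5,7,8-tetramethyl-2-[(4R,8S)-4,8,12-trimethyltridec-12-en-1-yl]chroman-6-yl]oxy}silane, via n-alkyl(diisobutyl)alane 18 (not isolated), via carboalumination alane 19 (not isolated)
Conditions: 17 (1.5 equiv), iBu2AlH (1.5 equiv), hexane, 60 °C; then 9, (−)-(NMI)2ZrCl2 (5 mol %), (iBuAlO)n, CH2Cl2, 0 to 23 °C; then 2 M HCl, 0 °C
Reagents that add atoms: none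
Why: Thermal syn-addition of Al–H to the monosubstituted C5'=C6' alkene of 17 puts aluminium on C5' (the 1,1-disubstituted C12'=C13' alkene adds far more slowly); this n-alkyl group passes to the cationic chiral zirconocene, the vinyl group of 9 inserts into the Zr–C bond with carbon going to the inner carbon C4' and metal to the outer one, the new alkyl returns to aluminium, and protonolysis of the C–Al bond turns the outer carbon into the C4' methyl group. The closest known reaction type is the zirconium-catalysed asymmetric carboalumination of 1-alkenes (ZACA reaction) with higher n-alkylalanes made by hydroalumination, followed by protonolysis to a methyl branch. No ring is closed. The C4' stereocentre is set by the chiral bis(1-neomenthylindenyl)zirconium catalyst, which selects the alkene face (catalyst control, since C2 and C8' are too remote to interfere), and C2 and C8' are not touched. The step needs chemoselectivity for the monosubstituted alkene, which should hold because zirconocene alkyls do not insert 1,1-disubstituted alkenes and the β-branched product alane 19 does not add again; it also needs transfer of the n-alkyl and not the isobutyl groups, which their lower steric demand and the chlorinated solvent (which suppresses β-hydride transfer) should favour.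

**Step 13**
Reactants: 20 tert-butyldimethyl{[(2R)-2,5,7,8-tetramethyl-2-[(4R,8S)-4,8,12-trimethyltridec-12-en-1-yl]chroman-6-yl]oxy}silane
Product: 21 (2R)-2,5,7,8-tetramethyl-2-[(4R,8S)-4,8,12-trimethyltridec-12-en-1-yl]chroman-6-ol
Conditions: Bu4NF, THF, 0 °C, under argon; aq. NH4Cl
Reagents that add atoms: none
Why: Fluoride-induced cleavage of the aryl silyl ether, which leaves the terminal alkene and all stereocentres untouched.

**Compound list**
1 | (S)-Trolox, (2S)-6-hydroxy-2,5,7,8-tetramethylchromane-2-carboxylic acid | OC(=O)[C@]1(C)CCc2c(C)c(O)c(C)c(C)c2O1 | starting material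
2 | methyl (2S)-6-hydroxy-2,5,7,8-tetramethylchromane-2-carboxylate | COC(=O)[C@]1(C)CCc2c(C)c(O)c(C)c(C)c2O1 | intermediate
3 | methyl (2S)-6-(tert-butyldimethylsilyloxy)-2,5,7,8-tetramethylchromane-2-carboxylate | COC(=O)[C@]1(C)CCc2c(C)c(O[Si](C)(C)C(C)(C)C)c(C)c(C)c2O1 | intermediate
4 | (2S)-6-(tert-butyldimethylsilyloxy)-2,5,7,8-tetramethylchromane-2-carbaldehyde | O=C[C@]1(C)CCc2c(C)c(O[Si](C)(C)C(C)(C)C)c(C)c(C)c2O1 | intermediate
5 | tert-butyldimethyl{[(2S)-2,5,7,8-tetramethyl-2-vinylchroman-6-yl]oxy}silane | C=C[C@]1(C)CCc2c(C)c(O[Si](C)(C)C(C)(C)C)c(C)c(C)c2O1 | intermediate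
6 | 9-{2-[(2R)-6-(tert-butyldimethylsilyloxy)-2,5,7,8-tetramethylchroman-2-yl]ethyl}-9-borabicyclo[3.3.1]nonane | B1(CC[C@]3(C)CCc4c(C)c(O[Si](C)(C)C(C)(C)C)c(C)c(C)c4O3)C2CCCC1CCC2 | intermediate
7 | 2-[(2S)-6-(tert-butyldimethylsilyloxy)-2,5,7,8-tetramethylchroman-2-yl]ethanol | OCC[C@]1(C)CCc2c(C)c(O[Si](C)(C)C(C)(C)C)c(C)c(C)c2O1 | intermediate
8 | 2-[(2S)-6-(tert-butyldimethylsilyloxy)-2,5,7,8-tetramethylchroman-2-yl]ethyl 4-methylbenzenesulfonate | Cc1ccc(cc1)S(=O)(=O)OCC[C@]1(C)CCc2c(C)c(O[Si](C)(C)C(C)(C)C)c(C)c(C)c2O1 | intermediate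
9 | tert-butyldimethyl{[(2R)-2,5,7,8-tetramethyl-2-(pent-4-en-1-yl)chroman-6-yl]oxy}silane | C=CCCC[C@]1(C)CCc2c(C)c(O[Si](C)(C)C(C)(C)C)c(C)c(C)c2O1 | intermediate
10 | (4R)-4-benzyl-3-propanoyl-1,3-oxazolidin-2-one | CCC(=O)N1[C@H](Cc2ccccc2)COC1=O | starting material
11 | sodium (Z)-enolate of 10 | C/C=C(\[O-])N1[C@H](Cc2ccccc2)COC1=O.[Na+] | intermediate
12 | (4R)-4-benzyl-3-[(2S)-2-methylpent-4-enoyl]-1,3-oxazolidin-2-one | C=CC[C@H](C)C(=O)N1[C@H](Cc2ccccc2)COC1=O | intermediate
13 | (2S)-2-methylpent-4-en-1-ol | C=CC[C@H](C)CO | intermediate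
14 | (2S)-2-methylpent-4-en-1-yl 4-methylbenzenesulfonate | C=CC[C@H](C)COS(=O)(=O)c1ccc(C)cc1 | intermediate
15 | 4-bromo-2-methylbut-1-ene | C=C(C)CCBr | starting material
16 | (3-methylbut-3-en-1-yl)magnesium bromide | C=C(C)CC[Mg]Br | intermediate
17 | (4R)-4,8-dimethylnona-1,8-diene | C=CC[C@H](C)CCCC(C)=C | intermediate
18 | [(4R)-4,8-dimethylnon-8-en-1-yl]bis(2-methylpropyl)alane | CC(C)C[Al](CC(C)C)CCC[C@H](C)CCCC(C)=C | intermediate
19 | [(2R,6S)-2-{3-[(2R)-6-(tert-butyldimethylsilyloxy)-2,5,7,8-tetramethylchroman-2-yl]propyl}-6,10-dimethylundec-10-en-1-yl]bis(2-methylpropyl)alane | CC(C)C[Al](CC(C)C)C[C@H](CCC[C@H](C)CCCC(C)=C)CCC[C@]1(C)CCc2c(C)c(O[Si](C)(C)C(C)(C)C)c(C)c(C)c2O1 | intermediate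
20 | tert-butyldimethyl{[(2R)-2,5,7,8-tetramethyl-2-[(4R,8S)-4,8,12-trimethyltridec-12-en-1-yl]chroman-6-yl]oxy}silane | C=C(C)CCC[C@@H](C)CCC[C@@H](C)CCC[C@]1(C)CCc2c(C)c(O[Si](C)(C)C(C)(C)C)c(C)c(C)c2O1 | intermediate
21 | (2R)-2,5,7,8-tetramethyl-2-[(4R,8S)-4,8,12-trimethyltridec-12-en-1-yl]chroman-6-ol | C=C(C)CCC[C@@H](C)CCC[C@@H](C)CCC[C@]1(C)CCc2c(C)c(O)c(C)c(C)c2O1 | target

**Step count**
Total: 13 steps. Longest linear sequence: 9 steps (steps 1 to 7, 12 and 13).

**Steps most likely to fail**

Step 12. Transfer of the n-alkyl group from alane 18 may be slow, or be outrun by hydrometalation of 9 through β-hydride transfer from the isobutyl groups, and face selection at C4' may be incomplete, leaving an epimer that is hard to remove. The fallback makes the same bond by a stereospecific substitution. From 9, Wacker oxidation (PdCl2, CuCl, O2, DMF–H2O) should give the methyl ketone F1. Reduction with an (R)-selective alcohol dehydrogenase (ketoreductase class, NADPH with isopropanol recycling) should give the (R)-carbinol F2, and TsCl in pyridine the secondary tosylate F3. From 17, hydroalumination to alane 18 as in step 12, then dry O2 and acidic work-up, should give the primary alcohol F4; CBr4 and PPh3 should give the bromide F5, and Mg in THF the Grignard reagent F6. Copper-catalysed coupling of F3 with F6 (copper iodide CuI, TMEDA, LiOMe, THF, 0 °C), an SN2 displacement with inversion at the secondary carbon, should return the route at 20.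

Step 3. The aluminium hemiacetal may collapse before the quench, so that over-reduction to the primary alcohol competes with the aldehyde. The fallback separates the two redox events. From 3, exhaustive reduction with excess iBu2AlH in CH2Cl2 at 0 °C should give the primary alcohol F7, and Dess–Martin periodinane in CH2Cl2 should oxidise it back to the aldehyde, returning at 4.

Step 7. Displacement of the tosylate may be slow against elimination to the vinyl compound or against attack of excess Grignard reagent on the aryl silyl ether. The fallback uses a radical instead of a polar C–C bond formation. From 7, I2, PPh3 and imidazole in CH2Cl2 should give the primary iodide F8, and a Keck radical allylation (allyltributylstannane, AIBN, toluene, 80 °C) should return the route at 9.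

**Further compounds**
F1 | step 12 | 5-[(2R)-6-(tert-butyldimethylsilyloxy)-2,5,7,8-tetramethylchroman-2-yl]pentan-2-one | CC(=O)CCC[C@]1(C)CCc2c(C)c(O[Si](C)(C)C(C)(C)C)c(C)c(C)c2O1
F2 | step 12 | (2R)-5-[(2R)-6-(tert-butyldimethylsilyloxy)-2,5,7,8-tetramethylchroman-2-yl]pentan-2-ol | C[C@@H](O)CCC[C@]1(C)CCc2c(C)c(O[Si](C)(C)C(C)(C)C)c(C)c(C)c2O1
F3 | step 12 | (2R)-5-[(2R)-6-(tert-butyldimethylsilyloxy)-2,5,7,8-tetramethylchroman-2-yl]pentan-2-yl 4-methylbenzenesulfonate | C[C@@H](OS(=O)(=O)c1ccc(C)cc1)CCC[C@]1(C)CCc2c(C)c(O[Si](C)(C)C(C)(C)C)c(C)c(C)c2O1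
F4 | step 12 | (4R)-4,8-dimethylnon-8-en-1-ol | C=C(C)CCC[C@@H](C)CCCO
F5 | step 12 | (6R)-9-bromo-2,6-dimethylnon-1-ene | C=C(C)CCC[C@@H](C)CCCBr
F6 | step 12 | [(4R)-4,8-dimethylnon-8-en-1-yl]magnesium bromide | C=C(C)CCC[C@@H](C)CCC[Mg]Br
F7 | step 3 | [(2S)-6-(tert-butyldimethylsilyloxy)-2,5,7,8-tetramethylchroman-2-yl]methanol | OC[C@]1(C)CCc2c(C)c(O[Si](C)(C)C(C)(C)C)c(C)c(C)c2O1
F8 | step 7 | tert-butyl{[(2S)-2-(2-iodoethyl)-2,5,7,8-tetramethylchroman-6-yl]oxy}dimethylsilane | ICC[C@]1(C)CCc2c(C)c(O[Si](C)(C)C(C)(C)C)c(C)c(C)c2O1
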